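**Retrosynthetic overview**
- The 20,7β-lactone (last ring) is opened to the free C20 acid of (15S)-16-acetoxycarnosic acid. Forward, anodic oxidation of the catechol gives a quinone methide that the C20 carboxylate closes, which sets C7.
- The catechol and the acid are masked as two Troc carbonates and a spent 4-nitrosobenzyl ester, all removed by zinc in one operation.
- The C16–O bond is cut back to a methyl C–H of the isopropyl group. Forward, a 4-nitrobenzyl ester on C20 lies over the β face of ring C and, on irradiation, passes one nitro oxygen to the β-face methyl, which sets C15.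
- Rings A, B and C with C5 and C10 are bought as carnosic acid; the template comes from 4-nitrobenzyl bromide.
- Ring order: A, B, C bought; lactone ring closed last.

Assumption: carnosic acid (bulk rosemary extract, single (5S,10R) enantiomer) counts as a commercial starting material. Abietane numbering is used, and the target read from the SMILES is (5S,7S,10R,15S)-16-acetoxycarnosol.

**Route**

Step 1
Reactants: 1 carnosic acid; 2 4-nitrobenzyl bromide
Product: 4 carnosic acid 4-nitrobenzyl ester 11,12-bis(2,2,2-trichloroethyl carbonate), via carnosic acid 4-nitrobenzyl ester 3 (not isolated)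
Conditions: KHCO3 (1.2 equiv), DMF, rt, Ar; then pyridine, TrocCl (3 equiv), DMAP (cat.), 0 °C to rt
Reagents that add atoms: 2,2,2-trichloroethyl chloroformate (TrocCl), ClC(=O)OCC(Cl)(Cl)Cl
Why: KHCO3 deprotonates only the carboxylic acid (pKa about 5 against about 10 for the phenols), so the carboxylate alone is alkylated by the benzylic bromide (SN2 esterification), and pyridine/DMAP acylation then caps both phenols as carbonates that have no weak C–H bond and raise the oxidation potential of ring C beyond the reach of an excited nitroarene; no stereocenter is touched.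

Step 2
Reactants: 4 carnosic acid 4-nitrobenzyl ester 11,12-bis(2,2,2-trichloroethyl carbonate)
Product: 7 (15S)-16-acetoxycarnosic acid 4-nitrosobenzyl ester 11,12-bis(2,2,2-trichloroethyl carbonate), via ansa N-aryl-N-hydroxy-O-alkylhydroxylamine 5 (not isolated), via 16-hydroxy 4-nitrosobenzyl ester 6 (not isolated)
Conditions: hν (390 nm LEDs), degassed PhCF3/(CF3)2CHOH 4:1, 1 mM, 25 °C; then concentrate, Ac2O, pyridine, 0 °C to rt
Reagents that add atoms: acetic anhydride, CC(=O)OC(C)=O
Why: Proposed new method: a template-directed photochemical C–H hydroxylation that tells two diastereotopic methyl groups apart — the rigid 4-nitrobenzyl ester keeps its nitro oxygen about 6.5–8.5 Å from C20, too far to reach any hydrogen of ring A or ring B but right for stacking on the β face of ring C, where the triplet nitro group abstracts hydrogen from the β-face methyl of the isopropyl group (whose C15–H lies in the arene plane pointing at the O12 carbonate, a 1,3-allylic-strain rotamer lock that also removes benzylic activation of C15–H), the radical pair recombines at oxygen to 5, and 5 fragments to alcohol 6 and the nitrosoarene, so C10 fixes C15 as S before in-flask acetylation; the closest known reaction types are anaerobic C–H hydroxylation by photoexcited nitroarenes and Breslow-type remote functionalisation of steroids through ester-tethered photoexcited arenes, which has been used at tertiary C–H but not to set a stereocenter by choosing one methyl of an isopropyl group.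

Step 3
Reactants: 7 (15S)-16-acetoxycarnosic acid 4-nitrosobenzyl ester 11,12-bis(2,2,2-trichloroethyl carbonate)
Product: 9 (15S)-16-acetoxycarnosic acid, via 4-aminobenzyl ester 8 (not isolated)
Conditions: Zn dust (excess), AcOH/THF 1:1, rt to 40 °C, Ar; work-up with degassed dilute HCl
Reagents that add atoms: none
Why: Zinc in acetic acid removes both Troc carbonates by reductive β-elimination and loss of CO2 and reduces the nitroso group to the aniline, whose 4-aminobenzyl ester 8 collapses by 1,6-elimination (the standard reductive removal of 4-nitrobenzyl esters), while the primary acetate and all stereocenters are untouched.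

Step 4
Reactants: 9 (15S)-16-acetoxycarnosic acid
Product: 12 (15S)-16-acetoxycarnosol, via o-quinone 10 (not isolated), via p-quinone methide 11 (not isolated)
Conditions: divided cell, graphite felt anode, Pt cathode, 0.1 M LiClO4 in MeCN, 2,6-lutidine (2.2 equiv), +0.5 V vs Ag/AgCl (first anodic wave, set from a voltammogram of 9), 2.0 F/mol, 0 °C, Ar; then current off, rt, 2 h
Reagents that add atoms: none
Why: Anodic two-electron oxidation of the catechol gives o-quinone 10, which tautomerises through the well-aligned C7–H to p-quinone methide 11 and is trapped by the C20 carboxylate (the carnosic acid to carnosol oxidative lactonisation); the carboxylate is held on the β face by C10, so the new C7–O bond can only be β (7S), and the in-plane C15–H is not enolised.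

Expected by-products of step 2 are the 15R epimer (from the minor isopropyl rotamer; estimated dr at least 5:1) and some 15-hydroxy regioisomer. Both are removed by chromatography at 7 or crystallisation at 9.

**Compound list**

1 | carnosic acid | CC(C)c1cc2c(c(O)c1O)[C@@]1(C(=O)O)CCCC(C)(C)[C@@H]1CC2 | starting material
2 | 4-nitrobenzyl bromide | O=[N+]([O-])c1ccc(CBr)cc1 | starting material
3 | carnosic acid 4-nitrobenzyl ester | CC(C)c1cc2c(c(O)c1O)[C@@]1(C(=O)OCc3ccc(cc3)[N+](=O)[O-])CCCC(C)(C)[C@@H]1CC2 | intermediate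
4 | carnosic acid 4-nitrobenzyl ester 11,12-bis(2,2,2-trichloroethyl carbonate) | CC(C)c1cc2c(c(OC(=O)OCC(Cl)(Cl)Cl)c1OC(=O)OCC(Cl)(Cl)Cl)[C@@]1(C(=O)OCc3ccc(cc3)[N+](=O)[O-])CCCC(C)(C)[C@@H]1CC2 | intermediate
5 | ansa N-aryl-N-hydroxy-O-alkylhydroxylamine (C16–O–N(OH)–aryl bridge over the β face) | ON1OC[C@@H](C)c2cc3c(c(OC(=O)OCC(Cl)(Cl)Cl)c2OC(=O)OCC(Cl)(Cl)Cl)[C@@]2(C(=O)OCc4ccc1cc4)CCCC(C)(C)[C@@H]2CC3 | intermediate
6 | (15S)-16-hydroxycarnosic acid 4-nitrosobenzyl ester 11,12-bis(2,2,2-trichloroethyl carbonate) | OC[C@@H](C)c1cc2c(c(OC(=O)OCC(Cl)(Cl)Cl)c1OC(=O)OCC(Cl)(Cl)Cl)[C@@]1(C(=O)OCc3ccc(N=O)cc3)CCCC(C)(C)[C@@H]1CC2 | intermediate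
7 | (15S)-16-acetoxycarnosic acid 4-nitrosobenzyl ester 11,12-bis(2,2,2-trichloroethyl carbonate) | CC(=O)OC[C@@H](C)c1cc2c(c(OC(=O)OCC(Cl)(Cl)Cl)c1OC(=O)OCC(Cl)(Cl)Cl)[C@@]1(C(=O)OCc3ccc(N=O)cc3)CCCC(C)(C)[C@@H]1CC2 | intermediate
8 | (15S)-16-acetoxycarnosic acid 4-aminobenzyl ester | CC(=O)OC[C@@H](C)c1cc2c(c(O)c1O)[C@@]1(C(=O)OCc3ccc(N)cc3)CCCC(C)(C)[C@@H]1CC2 | intermediate
9 | (15S)-16-acetoxycarnosic acid | CC(=O)OC[C@@H](C)c1cc2c(c(O)c1O)[C@@]1(C(=O)O)CCCC(C)(C)[C@@H]1CC2 | intermediate
10 | (15S)-16-acetoxycarnosic acid o-quinone (11,12-dione) | CC(=O)OC[C@@H](C)C1=CC2=C(C(=O)C1=O)[C@@]1(C(=O)O)CCCC(C)(C)[C@@H]1CC2 | intermediate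
11 | p-quinone methide tautomer (C7=C8, 11-hydroxy, 12-oxo) | CC(=O)OC[C@@H](C)C1=CC2=CC[C@H]3C(C)(C)CCC[C@]3(C(=O)O)C2=C(O)C1=O | intermediate
12 | (15S)-16-acetoxycarnosol, (5S,7S,10R,15S) | CC(=O)OC[C@@H](C)c1cc2c(c(O)c1O)[C@@]13CCCC(C)(C)[C@@H]1C[C@@H]2OC3=O | target

**Step count and risks**

Total steps: 4. Longest linear sequence: 4 (from carnosic acid).

Most likely to fail, in this order:

Step 2 (the new photochemical step). Risks: a short triplet lifetime, abstraction at C15–H from the minor rotamer, or folding of the template over ring A. Fallback with known chemistry, setting out from 1 and returning at 12: the template is abandoned and C16 is reached through the alkene. 1 is oxidised with Ag2O (Et2O, then MeOH) to carnosol F1 and acetylated (Ac2O, pyridine) to carnosol 11,12-diacetate F2. Wohl–Ziegler bromination (NBS, cat. dibenzoyl peroxide, PhCF3, 80 °C) at C15, the only well-placed benzylic position now that C7–H is a bridgehead hydrogen in the ring plane, gives 15-bromocarnosol 11,12-diacetate F3. Dehydrobromination (Li2CO3, DMF, 100 °C) gives 15,16-didehydrocarnosol 11,12-diacetate F4. Hydroboration and oxidation (9-BBN, THF; then Me3NO) give 16-hydroxycarnosol 11,12-diacetate F5 as a roughly 1:1 mixture of C15 epimers. After acetylation, (15S)-16-acetoxycarnosol 11,12-diacetate F6 is separated by preparative HPLC, and hydrazine hydrate (THF/MeOH, 0 °C) removes the two aryl acetates selectively to give 12. This fallback gives up control of C15 and loses half the material.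

Step 4 (anodic lactonisation). Risk: the product is again a catechol and can be over-oxidised if the quinone isomerises while current still flows. Fallback, setting out from 9 and returning at 12: the lactone C–O bond is made by benzylic substitution on a protected catechol instead of through the quinone. 9 is re-protected (TrocCl, pyridine; aqueous work-up) as (15S)-16-acetoxycarnosic acid 11,12-bis(2,2,2-trichloroethyl carbonate) F7. Bromination at C7 (NBS, cat. dibenzoyl peroxide, PhCF3, 80 °C) gives 7α-bromo-(15S)-16-acetoxycarnosic acid 11,12-bis(2,2,2-trichloroethyl carbonate) F8. Carboxylate displacement with inversion (NaHCO3, DMF, rt) closes the ring to (15S)-16-acetoxycarnosol 11,12-bis(2,2,2-trichloroethyl carbonate) F9, and Zn/AcOH then frees the catechol to give 12.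

Step 3 (global unmasking). Risk: the 1,6-elimination of the hindered 4-aminobenzyl ester may stall in acetic acid. Fallback, setting out from 8 and returning at 9: the amino ester 8 (Troc groups already gone) is isolated by extraction and its benzylic C–O bond is cut by catalytic hydrogenolysis (H2 1 atm, Pd/C, EtOAc, rt) instead of by self-immolation. This makes no compound outside the list (F0).

**Further compounds**
F1 | step 2 | carnosol | CC(C)c1cc2c(c(O)c1O)[C@@]13CCCC(C)(C)[C@@H]1C[C@@H]2OC3=O
F2 | step 2 | carnosol 11,12-diacetate | CC(C)c1cc2c(c(OC(C)=O)c1OC(C)=O)[C@@]13CCCC(C)(C)[C@@H]1C[C@@H]2OC3=O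
F3 | step 2 | 15-bromocarnosol 11,12-diacetate | CC(C)(Br)c1cc2c(c(OC(C)=O)c1OC(C)=O)[C@@]13CCCC(C)(C)[C@@H]1C[C@@H]2OC3=O
F4 | step 2 | 15,16-didehydrocarnosol 11,12-diacetate | C=C(C)c1cc2c(c(OC(C)=O)c1OC(C)=O)[C@@]13CCCC(C)(C)[C@@H]1C[C@@H]2OC3=O
F5 | step 2 | (15RS)-16-hydroxycarnosol 11,12-diacetate | OCC(C)c1cc2c(c(OC(C)=O)c1OC(C)=O)[C@@]13CCCC(C)(C)[C@@H]1C[C@@H]2OC3=O
F6 | step 2 | (15S)-16-acetoxycarnosol 11,12-diacetate | CC(=O)OC[C@@H](C)c1cc2c(c(OC(C)=O)c1OC(C)=O)[C@@]13CCCC(C)(C)[C@@H]1C[C@@H]2OC3=O
F0 | step 3 | none | none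
F7 | step 4 | (15S)-16-acetoxycarnosic acid 11,12-bis(2,2,2-trichloroethyl carbonate) | CC(=O)OC[C@@H](C)c1cc2c(c(OC(=O)OCC(Cl)(Cl)Cl)c1OC(=O)OCC(Cl)(Cl)Cl)[C@@]1(C(=O)O)CCCC(C)(C)[C@@H]1CC2
F8 | step 4 | 7α-bromo-(15S)-16-acetoxycarnosic acid 11,12-bis(2,2,2-trichloroethyl carbonate) | CC(=O)OC[C@@H](C)c1cc2c(c(OC(=O)OCC(Cl)(Cl)Cl)c1OC(=O)OCC(Cl)(Cl)Cl)[C@@]1(C(=O)O)CCCC(C)(C)[C@@H]1C[C@H]2Br
F9 | step 4 | (15S)-16-acetoxycarnosol 11,12-bis(2,2,2-trichloroethyl carbonate) | CC(=O)OC[C@@H](C)c1cc2c(c(OC(=O)OCC(Cl)(Cl)Cl)c1OC(=O)OCC(Cl)(Cl)Cl)[C@@]13CCCC(C)(C)[C@@H]1C[C@@H]2OC3=O
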